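## The problem

Compound 16 is a C–O–C biflavone: two 5-hydroxy-7-methoxyflavone units joined by a diaryl ether from C4' of ring B (unit 1, rings A, C, B) to C8'' of ring D (unit 2, rings D, E, F). It has no stereocentres, so the task is one of regiochemistry and of keeping five oxygen functions apart: two chelated 5-hydroxyl groups, two 7-methyl ethers and one free 4'''-phenol that must stay masked until the end. Ring D is a pentasubstituted benzene in which only C6'' carries hydrogen. Its ether oxygen at C8'' is wedged between the C7'' methoxy group and the pyranone oxygen O1'', so any aryl–oxygen coupling there meets an electron-rich, doubly ortho-substituted partner. The two 4-pyranone rings open with hot alkali or hard nucleophiles, the methyl ethers do not survive strong Lewis acids, and the phenols are easily oxidised, so the late steps must be mild. Unit 1 is the easy half: ring A is available as a symmetric 2,6-dihydroxy-4-methoxyphenyl ketone and ring C follows from a 1,3-diketone. The enabling feature is the oxygenation pattern of ring D: C5''–OH and C7''–OMe stand 1,3 to each other, C8'' is next to C7'', and the C4a''–C8a'' bond is the C5=C6 bond of a 2-aryl-4-pyranone. Ring D can therefore be grown from a 1,3-dioxygenated butadiene (C5'' to C8'') onto a preformed pyranone (rings E and F), with the C8''–O bond already present as an ordinary alkyl aryl ether.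

## Retrosynthesis

**16 from 15.** The first cut is the O–CH2 bond of a benzyl ether, giving 15. The 4'''-phenol is the only hydroxyl group that needs a mask; the two 5-hydroxyl groups are chelated to their carbonyl groups and are carried free. Hydrogenolysis is neutral and touches neither the methyl ethers nor the diaryl ether.

**15 from 14, and 14 from 12 and 13.** Unit 1 is removed next. Cutting O1–C2 of ring C gives the 1,3-diketone 14, and cutting C2–C3 of the diketone gives methyl ester 12 and the commercial acetophenone 13. The alternative of carrying a finished unit 1 through the ring-D construction was rejected, because a second chelated phenol and a second pyranone would then meet LiN(iPr)2 and a silyl ketene acetal. A methyl ester is small, survives those steps and is itself the acyl donor. Ring A of 13 is symmetric, so the cyclodehydration cannot give a regioisomer. The forward steps ask for a Claisen condensation of a polyanion in the presence of one flavone, and an acid-mediated ring closure.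

**12 from 4 and 10.** This is the central cut: C8''–C8a'' and C5''–C4a'' of ring D are broken together. The four carbons C5'' to C8'' become the 4-aryloxy-1,3-dioxygenated diene 4, and C4a''/C8a'' become C5/C6 of the sulfinylpyranone 10. Cutting the diaryl ether instead would leave an aryl–oxygen coupling at the most hindered position of the molecule. Cutting ring E instead would leave ring D and its hindered ether still to be made. The precursors are far simpler than 12: 4 is an acyclic ester derivative and 10 is a monocyclic pyranone. The forward reaction must deliver one regiochemistry (aryloxy next to O1'') and must aromatise without an external oxidant. The sulfinyl group provides the activation and the leaving group, and the ketene acetal carbon provides the remaining oxidation level.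

**4 from 3, and 3 from 1 and 2.** The silyl ketene acetal is taken back to the β-methoxy enoate 3 by removal of the silyl group and return of a γ-proton. Compound 3 is cut at the O–CH2 bond into methyl 4-hydroxybenzoate 1 and the chlorocrotonate 2. The bond that will become the crowded C8''–O ether is thus made by SN2 displacement at a primary allylic carbon, the least demanding way to make it.

**10 from 9, 9 from 6 and 7, and 6 from 5.** The sulfoxide comes from sulfide 9 by oxidation. Pyranone 9 is cut at O1–C6 and at C2–C3, through the enaminodiketone 8, into the thio-substituted enaminone 6 and 4-(benzyloxy)benzoyl chloride 7. Compound 6 comes from commercial (phenylsulfanyl)acetone 5 and an amide acetal. Halogenating a 2-aryl-4-pyranone and then introducing sulfur was not chosen, because electrophilic attack could occur at C3 (next to the electron-rich aryl group) as well as at C5. Carrying sulfur in from 5 fixes its position by construction and saves a step. The aryl group on sulfur is lost in the key step, so phenyl is used because 5 is commercial.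

## Roads not taken

**Alternative 1:** anodic closure of ring E at an aryl carbon. The cut is O1''–C8a''. In the forward sense the 1,3-diketone tert-butyl 4-{5-[3-(4-isopropoxyphenyl)-3-oxopropanoyl]-2,4-dimethoxyphenoxy}benzoate A1 would be oxidised at constant current so that its enol oxygen attacks C8a'', giving tert-butyl 4-{[2-(4-isopropoxyphenyl)-5,7-dimethoxy-4-oxo-4H-chromen-8-yl]oxy}benzoate A2.
- Merit: the diaryl ether is made while C8a'' still carries hydrogen, so the phenol being arylated has only one ortho substituent. In this respect the road is better than any late coupling, and as good as the chosen plan.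
- Merit: A1 is assembled by routine diketone chemistry, and no sulfur auxiliary is needed.
- Weak point: C8a'' is meta to both methoxy groups, so the radical cation of ring D has little positive character there. The other ortho carbon, C5'', is activated and carries a methoxy group, which invites ipso attack and the wrong chromone.
- Weak point: the diketone itself and the trioxygenated ring can be over-oxidised.
- Weak point: after the key step the C5'' methyl ether must be cleaved selectively, the isopropyl ether and the tert-butyl ester removed, and the acid re-activated before unit 1 can be built. The endgame is longer than the three steps that follow 12.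
- Comparison: both key steps lack direct precedent. The chosen plan sets an unambiguous polarity-controlled regiochemistry and a product (12) with every oxygen already differentiated against the easier ether formation of this road.

**Alternative 2:** Friedel–Crafts closure of ring E at C4''–C4a''. The acid (2Z)-3-[4-(benzyloxy)phenyl]-3-{2-[4-(5-hydroxy-7-methoxy-4-oxo-4H-chromen-2-yl)phenoxy]-3,5-dimethoxyphenoxy}prop-2-enoic acid A3 would be activated (for example with P2O5 in MeSO3H) and would acylate ring D to give 2-[4-(benzyloxy)phenyl]-8-[4-(5-hydroxy-7-methoxy-4-oxo-4H-chromen-2-yl)phenoxy]-5,7-dimethoxy-4H-chromen-4-one A4.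
- Merit: the reaction type is established for chromones, and ring D has only one free ortho position, so the closure is regiochemically safe.
- Merit: unit 1 is already complete in A3, and A4 is one boron trihalide treatment (peri-demethylation and debenzylation together) from the target. This endgame is shorter than that of the chosen plan.
- Weak point: the hindered ether is not avoided but moved upstream. The ring-D phenol needed for A3 carries the C8'' aryloxy group between two oxygen substituents, and it must be made by exactly the crowded aryl–oxygen coupling that is the core problem.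
- Weak point: addition of that hindered phenol to an arylpropiolate gives E/Z mixtures, and the strongly acidic closure endangers the benzyl ether.
- Comparison: this road wins on precedent and on the number of steps after the key step. The chosen plan makes the C8''–O bond by SN2 at a primary carbon, needs no late selective demethylation and uses no strong acid on the assembled biflavone.

**Alternative 3:** biomimetic folding of a pyranone into ring A. The cut is C4a–C8a of unit 1. Under Mg(OMe)2 the lactone of 6-(4-{4-[2-(benzyloxy)-4,6-dimethoxyphenoxy]phenyl}-2,4-dioxobutyl)-4-methoxy-2H-pyran-2-one A5 would open, and the C4a methylene carbanion would attack the new ester carbonyl to give 1-{4-[2-(benzyloxy)-4,6-dimethoxyphenoxy]phenyl}-3-(2,6-dihydroxy-4-methoxyphenyl)propane-1,3-dione A6.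
- Merit: the 2,6-dihydroxy-4-methoxy pattern of ring A arises directly and without protecting groups.
- Weak point: the key step is spent on the part of the molecule that is commercially available as 13.
- Weak point: the polycarbonyl chain of A5 has several competing aldol and Claisen modes.
- Weak point: ring D in A6 has no carbon substituent at C4a''. Rings E and F must still be built by acylation between two oxygen substituents, followed by a selective C5'' demethylation, and the hindered ether has again been made by conventional coupling.
- Comparison: in step economy and in where it places its effort this road is inferior to the chosen plan. Its only advantage is that every reaction in it has a biosynthetic or classical counterpart.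

Key step: step 6

Assumption: diene 4 is drawn as the (1Z,3E) isomer, with the aryloxy group on the outer side of the s-cis diene; the geometry at the ketene acetal end is immaterial, since both diene termini become aromatic carbons.

## Route

Step 1
Reactants: 1 methyl 4-hydroxybenzoate; 2 methyl (2E)-4-chloro-3-methoxybut-2-enoate
Product: 3 methyl (2E)-3-methoxy-4-[4-(methoxycarbonyl)phenoxy]but-2-enoate
Conditions: K2CO3, KI (cat.), acetone, reflux
Reagents that add atoms: none
Why: Williamson ether synthesis; the phenoxide of 1 displaces the primary allylic chloride of 2 by SN2 with iodide catalysis. The β-methoxy enoate is a poor Michael acceptor, so O-alkylation at CH2 should dominate and the E geometry is untouched.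

Step 2
Reactants: 3 methyl (2E)-3-methoxy-4-[4-(methoxycarbonyl)phenoxy]but-2-enoate
Product: 4 methyl 4-{[(1Z,3E)-2,4-dimethoxy-4-[(trimethylsilyl)oxy]buta-1,3-dien-1-yl]oxy}benzoate
Conditions: LiN(iPr)2, Me3SiCl, THF, −78 °C (in situ quench); non-aqueous work-up, used crude
Reagents that add atoms: chlorotrimethylsilane, C[Si](C)(C)Cl
Why: γ-Deprotonation of a β-methoxy enoate and O-silylation of the extended enolate is the standard entry to 1,3-dimethoxy-1-silyloxybutadienes, and the OCH2 protons are the only acidic ones. Having Me3SiCl present during deprotonation keeps the dienolate from attacking the benzoate ester.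

Step 3
Reactants: 5 1-(phenylsulfanyl)propan-2-one
Product: 6 (3Z)-4-(dimethylamino)-3-(phenylsulfanyl)but-3-en-2-one
Conditions: Me2NCH(OMe)2, PhMe, 100 °C
Reagents that add atoms: N,N-dimethylformamide dimethyl acetal, COC(OC)N(C)C
Why: Condensation of an activated methylene with an amide acetal; the CH2 flanked by sulfur and the ketone is the more acidic site of 5, and the push-pull enaminone is the stable product. This step fixes sulfur at the future C5 of the pyranone.

Step 4
Reactants: 6 (3Z)-4-(dimethylamino)-3-(phenylsulfanyl)but-3-en-2-one (2 equiv); 7 4-(benzyloxy)benzoyl chloride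
Product: 9 2-[4-(benzyloxy)phenyl]-5-(phenylsulfanyl)-4H-pyran-4-one, via enaminodiketone 8 (not isolated)
Conditions: LiN(SiMe3)2 (2 equiv), THF, −78 °C; 7, −78 to 0 °C; then CF3CO2H, PhMe, rt
Reagents that add atoms: none
Why: Kinetic enolisation of the methyl ketone and C-acylation by the aroyl chloride (two enolates per acid chloride, since the diketone is more acidic) gives 8, whose enol oxygen adds to the enaminone β-carbon under acid with loss of dimethylamine. This acylation–cyclisation of β-heteroatom-substituted enones is an established 4-pyranone synthesis, and the benzyl ether tolerates brief CF3CO2H at room temperature.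

Step 5
Reactants: 9 2-[4-(benzyloxy)phenyl]-5-(phenylsulfanyl)-4H-pyran-4-one
Product: 10 2-[4-(benzyloxy)phenyl]-5-(phenylsulfinyl)-4H-pyran-4-one (racemic at sulfur)
Conditions: mCPBA (1.0 equiv), CH2Cl2, −40 to 0 °C
Reagents that add atoms: 3-chloroperoxybenzoic acid, OOC(=O)c1cccc(Cl)c1
Why: Sulfide-to-sulfoxide oxidation with one equivalent of peracid at low temperature; the electron-poor pyranone double bonds are not epoxidised. The sulfoxide forms as a racemate, which is immaterial because sulfur is expelled in step 6.

Step 6
Reactants: 4 methyl 4-{[(1Z,3E)-2,4-dimethoxy-4-[(trimethylsilyl)oxy]buta-1,3-dien-1-yl]oxy}benzoate (2 equiv); 10 2-[4-(benzyloxy)phenyl]-5-(phenylsulfinyl)-4H-pyran-4-one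
Product: 12 methyl 4-({2-[4-(benzyloxy)phenyl]-5-hydroxy-7-methoxy-4-oxo-4H-chromen-8-yl}oxy)benzoate, via sulfinyl cycloadduct 11 (not isolated)
Conditions: PhMe, 25 °C then 100 °C, argon; SiO2 work-up
Reagents that add atoms: none
Why: Proposed new method: the electron-rich diene 4 should add across C5=C6 of 10, the only pyranone double bond activated by both the ketone and the sulfinyl group, in a normal-demand [4+2] cycloaddition that may be concerted but asynchronous or may run as a vinylogous Mukaiyama–Michael addition followed by closure. The aryloxy-bearing terminus of 4 (the γ-carbon of the silyl ketene acetal and its most nucleophilic site) bonds to the electrophilic C6 (the future C8a''), and the acetal carbon then bonds to C5 (the future C4a''), so ring D is closed by intermolecular [4+2] annulation whose second bond, if the process is stepwise, forms by 6-(enolexo)-exo-trig attack of the sulfinyl-stabilised enolate on the oxocarbenium carbon. Suprafacial addition places the sulfinyl group and H8a'' cis in 11, so thermal syn elimination of benzenesulfenic acid restores the C4a''=C8a'' bond; the mixed methyl silyl ketal at C5'' then collapses to the ketone with loss of methoxytrimethylsilane, and the doubly vinylogous C8''–H shifts to oxygen to give the chelated phenol. The closest known reaction types are the regiocontrolled Diels–Alder aromatisations of 1,1,3-trioxygenated butadienes with halo- and sulfinylquinones and the cycloadditions of C3-activated chromones with oxygenated dienes that end in xanthones; a monocyclic 5-sulfinyl-4-pyranone has not been used in this role. The step needs regioselectivity (aryloxy at C8'', not at C5'') and site selectivity (C5=C6, not C2=C3): the first is secured by the polarity match just described, the second by the sulfinyl group and by the aryl substituent that blocks C2. All five stereogenic centres of 11 (C4a'', C5'', C8'', C8a'' and sulfur) are erased on aromatisation, so no stereocontrol is required. The C8''–O bond is already present as the ether made in step 1, so no aryl–oxygen coupling at the crowded position is needed.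

Step 7
Reactants: 12 methyl 4-({2-[4-(benzyloxy)phenyl]-5-hydroxy-7-methoxy-4-oxo-4H-chromen-8-yl}oxy)benzoate; 13 1-(2,6-dihydroxy-4-methoxyphenyl)ethan-1-one
Product: 14 1-[4-({2-[4-(benzyloxy)phenyl]-5-hydroxy-7-methoxy-4-oxo-4H-chromen-8-yl}oxy)phenyl]-3-(2,6-dihydroxy-4-methoxyphenyl)propane-1,3-dione
Conditions: LiN(SiMe3)2 (6 equiv), THF, −78 °C to rt; then aq. HCl
Reagents that add atoms: none
Why: Claisen condensation of the lithium polyanion of 13 (both phenoxides and the methyl ketone enolate) with the methyl ester. The 5''-OH of 12 is deprotonated first and its chelated phenoxide deactivates the pyranone towards addition; ring A is symmetric, so only one diketone can form.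

Step 8
Reactants: 14 1-[4-({2-[4-(benzyloxy)phenyl]-5-hydroxy-7-methoxy-4-oxo-4H-chromen-8-yl}oxy)phenyl]-3-(2,6-dihydroxy-4-methoxyphenyl)propane-1,3-dione
Product: 15 2-[4-(benzyloxy)phenyl]-5-hydroxy-8-[4-(5-hydroxy-7-methoxy-4-oxo-4H-chromen-2-yl)phenoxy]-7-methoxy-4H-chromen-4-one
Conditions: H2SO4 (cat.), AcOH, 90 °C
Reagents that add atoms: none
Why: Acid-catalysed cyclodehydration of a 2-hydroxyaryl 1,3-diketone closes ring C as the flavone; the two ortho hydroxyl groups of ring A are equivalent, so the 5-hydroxy-7-methoxy pattern follows without choice. Any benzyl ether lost here merely anticipates step 9.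

Step 9
Reactants: 15 2-[4-(benzyloxy)phenyl]-5-hydroxy-8-[4-(5-hydroxy-7-methoxy-4-oxo-4H-chromen-2-yl)phenoxy]-7-methoxy-4H-chromen-4-one
Product: 16 5-hydroxy-8-[4-(5-hydroxy-7-methoxy-4-oxo-4H-chromen-2-yl)phenoxy]-2-(4-hydroxyphenyl)-7-methoxy-4H-chromen-4-one
Conditions: H2 (1 atm), 10% Pd/C, THF–MeOH, rt
Reagents that add atoms: none
Why: Hydrogenolysis of the benzyl aryl ether over Pd/C at atmospheric pressure; the flavone C2=C3 bonds, the diaryl ether and the methyl ethers are inert under these conditions when the reaction is stopped at full conversion.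

## Compound list

1 | methyl 4-hydroxybenzoate | COC(=O)c1ccc(O)cc1 | starting material
2 | methyl (2E)-4-chloro-3-methoxybut-2-enoate | CO/C(CCl)=C/C(=O)OC | starting material
3 | methyl (2E)-3-methoxy-4-[4-(methoxycarbonyl)phenoxy]but-2-enoate | COC(=O)/C=C(/OC)COc1ccc(cc1)C(=O)OC | intermediate
4 | methyl 4-{[(1Z,3E)-2,4-dimethoxy-4-[(trimethylsilyl)oxy]buta-1,3-dien-1-yl]oxy}benzoate | COC(=O)c1ccc(O/C=C(OC)/C=C(\OC)O[Si](C)(C)C)cc1 | intermediate
5 | 1-(phenylsulfanyl)propan-2-one | CC(=O)CSc1ccccc1 | starting material
6 | (3Z)-4-(dimethylamino)-3-(phenylsulfanyl)but-3-en-2-one | CC(=O)/C(Sc1ccccc1)=C/N(C)C | intermediate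
7 | 4-(benzyloxy)benzoyl chloride | O=C(Cl)c1ccc(OCc2ccccc2)cc1 | starting material
8 | (4Z)-1-[4-(benzyloxy)phenyl]-5-(dimethylamino)-4-(phenylsulfanyl)pent-4-ene-1,3-dione (formed in the flask, not isolated) | O=C(CC(=O)/C(Sc1ccccc1)=C/N(C)C)c1ccc(OCc2ccccc2)cc1 | intermediate
9 | 2-[4-(benzyloxy)phenyl]-5-(phenylsulfanyl)-4H-pyran-4-one | O=c1cc(-c2ccc(OCc3ccccc3)cc2)occ1Sc1ccccc1 | intermediate
10 | 2-[4-(benzyloxy)phenyl]-5-(phenylsulfinyl)-4H-pyran-4-one (racemic at sulfur) | O=c1cc(-c2ccc(OCc3ccccc3)cc2)occ1S(=O)c1ccccc1 | intermediate
11 | methyl 4-({2-[4-(benzyloxy)phenyl]-5,7-dimethoxy-4-oxo-4a-(phenylsulfinyl)-5-[(trimethylsilyl)oxy]-4a,5,8,8a-tetrahydro-4H-chromen-8-yl}oxy)benzoate (cis ring fusion, mixture of diastereomers, formed in the flask, not isolated) | COC(=O)c1ccc(OC2C(OC)=CC(OC)(O[Si](C)(C)C)C3(S(=O)c4ccccc4)C(=O)C=C(c4ccc(OCc5ccccc5)cc4)OC23)cc1 | intermediate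
12 | methyl 4-({2-[4-(benzyloxy)phenyl]-5-hydroxy-7-methoxy-4-oxo-4H-chromen-8-yl}oxy)benzoate | COC(=O)c1ccc(Oc2c(OC)cc(O)c3c(=O)cc(-c4ccc(OCc5ccccc5)cc4)oc23)cc1 | intermediate
13 | 1-(2,6-dihydroxy-4-methoxyphenyl)ethan-1-one | CC(=O)c1c(O)cc(OC)cc1O | starting material
14 | 1-[4-({2-[4-(benzyloxy)phenyl]-5-hydroxy-7-methoxy-4-oxo-4H-chromen-8-yl}oxy)phenyl]-3-(2,6-dihydroxy-4-methoxyphenyl)propane-1,3-dione | COc1cc(O)c(C(=O)CC(=O)c2ccc(Oc3c(OC)cc(O)c4c(=O)cc(-c5ccc(OCc6ccccc6)cc5)oc34)cc2)c(O)c1 | intermediate
15 | 2-[4-(benzyloxy)phenyl]-5-hydroxy-8-[4-(5-hydroxy-7-methoxy-4-oxo-4H-chromen-2-yl)phenoxy]-7-methoxy-4H-chromen-4-one | COc1cc(O)c2c(=O)cc(-c3ccc(Oc4c(OC)cc(O)c5c(=O)cc(-c6ccc(OCc7ccccc7)cc6)oc45)cc3)oc2c1 | intermediate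
16 | 5-hydroxy-8-[4-(5-hydroxy-7-methoxy-4-oxo-4H-chromen-2-yl)phenoxy]-2-(4-hydroxyphenyl)-7-methoxy-4H-chromen-4-one | COc1cc(O)c2c(=O)cc(-c3ccc(Oc4c(OC)cc(O)c5c(=O)cc(-c6ccc(O)cc6)oc45)cc3)oc2c1 | target

## Step count and risks

Total steps: 9. Longest linear sequence: 7 steps (steps 3, 4, 5, 6, 7, 8, 9, from 5 to 16). The diene arm (steps 1 and 2) joins at step 6.

**Step 6 (key step, new method).** Three things are most likely to go wrong.
- The cycloaddition may be slow, because the pyranone is a vinylogous ester and only moderately activated. Desilylation of the diene by traces of acid or by the liberated sulfenic acid could then outrun it; the excess of 4 is meant to absorb this.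
- A stepwise pathway may stall after the first bond. The C6 adduct can expel sulfenic acid without ring closure, or the pyranone can open by retro-oxa-Michael cleavage of the O1–C6 bond.
- The ketal may collapse by loss of silanol instead of methoxysilane, which would leave C5'' as its methyl ether.

Fallback, by known chemistry and giving up the annulation of ring D: setting out from 13 and 7, LiN(SiMe3)2-mediated C-acylation would give 1-[4-(benzyloxy)phenyl]-3-(2,6-dihydroxy-4-methoxyphenyl)propane-1,3-dione F1, and cyclodehydration (H2SO4, AcOH) would give 2-[4-(benzyloxy)phenyl]-5-hydroxy-7-methoxy-4H-chromen-4-one F2. Elbs persulfate oxidation (K2S2O8, aqueous KOH, pyridine) would oxidise the position para to the 5-hydroxyl group by way of potassium 2-[4-(benzyloxy)phenyl]-5-hydroxy-7-methoxy-4-oxo-4H-chromen-8-yl sulfate F3, which aqueous HCl would hydrolyse to 2-[4-(benzyloxy)phenyl]-5,8-dihydroxy-7-methoxy-4H-chromen-4-one F4. Ullmann-type O-arylation of the non-chelated 8-hydroxyl group with methyl 4-iodobenzoate (CuI, picolinic acid, K3PO4, DMSO, 90 °C, argon) comes back to the route at 12. This fallback accepts the hindered aryl–oxygen coupling that the main plan was designed to avoid.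

**Step 2.** The dienolate may attack a benzoate ester before it is silylated. The diene may form as a geometric mixture in which the isomer with an inward aryloxy group cannot reach the s-cis conformation. The silyl ketene acetal may hydrolyse during isolation. Fallback, switching to the more robust bis(silyl enol ether) diene class, which is known with 4-aryloxy substituents: setting out from 3, aqueous HCl in THF would hydrolyse the enol ether to methyl 4-(4-methoxy-2,4-dioxobutoxy)benzoate F5. Double silylation (Me3SiOTf, NEt3, Et2O, 0 °C) would give methyl 4-{[(1Z,3E)-4-methoxy-2,4-bis(trimethylsilyloxy)buta-1,3-dien-1-yl]oxy}benzoate F6. Cycloaddition with 10 and aromatisation as in step 6, with loss of the 7-O-silyl group on work-up, would give methyl 4-({2-[4-(benzyloxy)phenyl]-5,7-dihydroxy-4-oxo-4H-chromen-8-yl}oxy)benzoate F7. Methylation of the non-chelated 7-hydroxyl group (MeI, K2CO3, acetone) comes back to the route at 12.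

**Step 4.** O-acylation of the enolate may compete with C-acylation, and the thio-substituted vinylogous amide may enolise incompletely, so that the acid chloride is consumed unproductively. Fallback, introducing sulfur after the ring is made: setting out from 7, acylation of the lithium enolate of commercial (E)-4-methoxybut-3-en-2-one and acid cyclisation (CF3CO2H) would give 2-[4-(benzyloxy)phenyl]-4H-pyran-4-one F8. α-Iodination by the addition–elimination protocol (I2, pyridine, CHCl3), in which pyridine can add only to the unsubstituted C6, would give 2-[4-(benzyloxy)phenyl]-5-iodo-4H-pyran-4-one F9. Copper-catalysed C–S coupling with thiophenol (CuI, 1,10-phenanthroline, K2CO3, DMF, 90 °C) comes back to the route at 9.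

**Step 7.** The electron-rich aryloxybenzoate is a sluggish acyl acceptor, so conversion may be incomplete. On prolonged reaction the enolate may add to C2'' of the flavone or open its pyranone ring. Fallback, by acyl transfer through oxygen: setting out from 12, LiOH in aqueous THF would give 4-({2-[4-(benzyloxy)phenyl]-5-hydroxy-7-methoxy-4-oxo-4H-chromen-8-yl}oxy)benzoic acid F10. Carbodiimide esterification (EDC·HCl, DMAP, CH2Cl2) with an excess of 13 would give 2-acetyl-3-hydroxy-5-methoxyphenyl 4-({2-[4-(benzyloxy)phenyl]-5-hydroxy-7-methoxy-4-oxo-4H-chromen-8-yl}oxy)benzoate F11. Baker–Venkataraman rearrangement (KOH, pyridine, 50 °C) comes back to the route at 14.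

## Further compounds

F1 | step 6 | 1-[4-(benzyloxy)phenyl]-3-(2,6-dihydroxy-4-methoxyphenyl)propane-1,3-dione | COc1cc(O)c(C(=O)CC(=O)c2ccc(OCc3ccccc3)cc2)c(O)c1
F2 | step 6 | 2-[4-(benzyloxy)phenyl]-5-hydroxy-7-methoxy-4H-chromen-4-one | COc1cc(O)c2c(=O)cc(-c3ccc(OCc4ccccc4)cc3)oc2c1
F3 | step 6 | potassium 2-[4-(benzyloxy)phenyl]-5-hydroxy-7-methoxy-4-oxo-4H-chromen-8-yl sulfate | COc1cc(O)c2c(=O)cc(-c3ccc(OCc4ccccc4)cc3)oc2c1OS(=O)(=O)[O-].[K+]
F4 | step 6 | 2-[4-(benzyloxy)phenyl]-5,8-dihydroxy-7-methoxy-4H-chromen-4-one | COc1cc(O)c2c(=O)cc(-c3ccc(OCc4ccccc4)cc3)oc2c1O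
F5 | step 2 | methyl 4-(4-methoxy-2,4-dioxobutoxy)benzoate | COC(=O)CC(=O)COc1ccc(cc1)C(=O)OC
F6 | step 2 | methyl 4-{[(1Z,3E)-4-methoxy-2,4-bis(trimethylsilyloxy)buta-1,3-dien-1-yl]oxy}benzoate | COC(=O)c1ccc(O/C=C(O[Si](C)(C)C)/C=C(\OC)O[Si](C)(C)C)cc1
F7 | step 2 | methyl 4-({2-[4-(benzyloxy)phenyl]-5,7-dihydroxy-4-oxo-4H-chromen-8-yl}oxy)benzoate | COC(=O)c1ccc(Oc2c(O)cc(O)c3c(=O)cc(-c4ccc(OCc5ccccc5)cc4)oc23)cc1
F8 | step 4 | 2-[4-(benzyloxy)phenyl]-4H-pyran-4-one | O=c1ccoc(-c2ccc(OCc3ccccc3)cc2)c1
F9 | step 4 | 2-[4-(benzyloxy)phenyl]-5-iodo-4H-pyran-4-one | O=c1cc(-c2ccc(OCc3ccccc3)cc2)occ1I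
F10 | step 7 | 4-({2-[4-(benzyloxy)phenyl]-5-hydroxy-7-methoxy-4-oxo-4H-chromen-8-yl}oxy)benzoic acid | OC(=O)c1ccc(Oc2c(OC)cc(O)c3c(=O)cc(-c4ccc(OCc5ccccc5)cc4)oc23)cc1
F11 | step 7 | 2-acetyl-3-hydroxy-5-methoxyphenyl 4-({2-[4-(benzyloxy)phenyl]-5-hydroxy-7-methoxy-4-oxo-4H-chromen-8-yl}oxy)benzoate | CC(=O)c1c(O)cc(OC)cc1OC(=O)c1ccc(Oc2c(OC)cc(O)c3c(=O)cc(-c4ccc(OCc5ccccc5)cc4)oc23)cc1
A1 | alternative 1 | tert-butyl 4-{5-[3-(4-isopropoxyphenyl)-3-oxopropanoyl]-2,4-dimethoxyphenoxy}benzoate | CC(C)Oc1ccc(cc1)C(=O)CC(=O)c1cc(Oc2ccc(cc2)C(=O)OC(C)(C)C)c(OC)cc1OC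
A2 | alternative 1 | tert-butyl 4-{[2-(4-isopropoxyphenyl)-5,7-dimethoxy-4-oxo-4H-chromen-8-yl]oxy}benzoate | CC(C)Oc1ccc(cc1)-c1cc(=O)c2c(OC)cc(OC)c(Oc3ccc(cc3)C(=O)OC(C)(C)C)c2o1
A3 | alternative 2 | (2Z)-3-[4-(benzyloxy)phenyl]-3-{2-[4-(5-hydroxy-7-methoxy-4-oxo-4H-chromen-2-yl)phenoxy]-3,5-dimethoxyphenoxy}prop-2-enoic acid | OC(=O)/C=C(\Oc1cc(OC)cc(OC)c1Oc1ccc(cc1)-c1cc(=O)c2c(O)cc(OC)cc2o1)c1ccc(OCc2ccccc2)cc1
A4 | alternative 2 | 2-[4-(benzyloxy)phenyl]-8-[4-(5-hydroxy-7-methoxy-4-oxo-4H-chromen-2-yl)phenoxy]-5,7-dimethoxy-4H-chromen-4-one | COc1cc(O)c2c(=O)cc(-c3ccc(Oc4c(OC)cc(OC)c5c(=O)cc(-c6ccc(OCc7ccccc7)cc6)oc45)cc3)oc2c1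
A5 | alternative 3 | 6-(4-{4-[2-(benzyloxy)-4,6-dimethoxyphenoxy]phenyl}-2,4-dioxobutyl)-4-methoxy-2H-pyran-2-one | COc1cc(=O)oc(CC(=O)CC(=O)c2ccc(Oc3c(OCc4ccccc4)cc(OC)cc3OC)cc2)c1
A6 | alternative 3 | 1-{4-[2-(benzyloxy)-4,6-dimethoxyphenoxy]phenyl}-3-(2,6-dihydroxy-4-methoxyphenyl)propane-1,3-dione | COc1cc(O)c(C(=O)CC(=O)c2ccc(Oc3c(OCc4ccccc4)cc(OC)cc3OC)cc2)c(O)c1
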